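**Retrosynthetic overview**
- Target 9 ⇐ phenolic amino aldehyde 5 in one flask: oxidative dearomatisation at the alkyl-bearing ortho carbon (C1–O), methanol oxa-Michael/aldol (C4–OMe, C5–C6), then exo epoxidation (C2–C3).
- Ring order: ring B is the phenol ring of L-o-tyrosine; a transient oxolane (lactol) forms first, then carbocycle A, then the oxirane. Carbocycle A and the oxirane, with six stereocentres, arise in the same operation.
- 5 ⇐ ester 4 (half-reduction) ⇐ amide coupling of L-o-tyrosine methyl ester 2 with (E)-dodec-2-enoic acid 3. The amino acid carbon (C7) is the only imported stereocentre.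
- Locants used for the core: C1 hydroxylated bridgehead, C2/C3 epoxide, C4 OMe, C5 bridgehead H, C6 OH, C7 N, C8 CH2, C9 C=O.

Assumption: L-o-tyrosine (2-hydroxy-L-phenylalanine) and (E)-dodec-2-enoic acid are bought as catalogue chemicals. The route is a paper design and has not been run.

**Route**

Step 1
Reactants: 1 L-o-tyrosine
Product: 2 L-o-tyrosine methyl ester hydrochloride
Conditions: SOCl2, MeOH, 0 °C to reflux
Reagents that add atoms: methanol CO; thionyl chloride ClS(Cl)=O
Why: Fischer-type esterification through in situ HCl/acyl chloride, in which the ammonium salt protects the amine and the α-centre is not touched (no new stereocentre).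

Step 2
Reactants: 2 L-o-tyrosine methyl ester hydrochloride; 3 (E)-dodec-2-enoic acid
Product: 4 methyl N-[(E)-dodec-2-enoyl]-L-o-tyrosinate
Conditions: EDC·HCl, HOBt, i-Pr2NEt, CH2Cl2, 0 °C to rt
Reagents that add atoms: none
Why: Carbodiimide/HOBt amide coupling, in which the HOBt ester acylates the primary amine much faster than the phenol and the stereocentre carries no activated carbonyl, so there is no azlactone racemisation (no new stereocentre).

Step 3
Reactants: 4 methyl N-[(E)-dodec-2-enoyl]-L-o-tyrosinate
Product: 5 N-[(E)-dodec-2-enoyl]-L-o-tyrosinal (stored as its chroman-2-ol lactol)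
Conditions: i-Bu2AlH (3.3 equiv), CH2Cl2, −78 °C; MeOH quench, aq. KNaC4H4O6
Reagents that add atoms: none
Why: Ester half-reduction, in which the tetrahedral aluminium hemiacetal (held further by the neighbouring aluminium phenoxide) survives until quench and the aldehyde then rests as the cyclic lactol, which shields the α-stereocentre from enolisation (no new stereocentre).

Step 4
Reactants: 5 N-[(E)-dodec-2-enoyl]-L-o-tyrosinal
Product: 9 target CNP0137540.1, via spirolactol dienone 6 (not isolated), via ortho-quinol aldehyde 7 (not isolated), via bicyclic alkene diol 8 (not isolated)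
Conditions: PhI(OAc)2 (1.05 equiv), MeCN, H2O (5 equiv), 0 °C, 15 min; then MeOH, K2CO3 (2.5 equiv), 0 °C, 1 h; then CH2Cl2, mCPBA (4 equiv), 0 °C to rt; one flask
Reagents that add atoms: water O; methanol CO; mCPBA (3-chloroperoxybenzoic acid) OOC(=O)c1cccc(Cl)c1
Why: Proposed new method: the aldehyde hydrate of 5 traps the PhI(OAc)2-generated phenoxenium at the alkyl-bearing ortho carbon (Kita-type dearomative spirocyclisation; closest known cases are the spirolactolisation of tyrosinal and the ortho-spirolactonisation of phenolic acids), with the amide expected to sit trans to the dienone carbonyl on the new oxolane so that the L-centre fixes C1 as S; carbonate in methanol then opens lactol 6 to 7, methoxide adds reversibly to C4, and the C5 enolate closes ring A by a chair-like, potassium-bridged aldol on the only face the tether can reach (oxa-Michael/aldol cascade of the kind known for para-quinol aldehydes), which places OMe anti to the new C5–C6 bond, the C6–OH syn to the C9 carbonyl and the amide equatorial, while bridgehead C5 blocks retro-Michael; finally mCPBA epoxidises the only electron-rich alkene of 8 on the open exo face, guided by the allylic bridgehead OH (Henbest-type epoxidation) and shielded on the endo face by ring A.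

**Compound list**

1 | L-o-tyrosine, (2S)-2-amino-3-(2-hydroxyphenyl)propanoic acid | N[C@@H](Cc1ccccc1O)C(=O)O | starting material
2 | methyl (2S)-2-amino-3-(2-hydroxyphenyl)propanoate hydrochloride | Cl.N[C@@H](Cc1ccccc1O)C(=O)OC | intermediate
3 | (E)-dodec-2-enoic acid | CCCCCCCCC/C=C/C(=O)O | starting material
4 | methyl (2S)-2-[(E)-dodec-2-enoylamino]-3-(2-hydroxyphenyl)propanoate | CCCCCCCCC/C=C/C(=O)N[C@@H](Cc1ccccc1O)C(=O)OC | intermediate
5 | (E)-N-[(2S)-1-(2-hydroxyphenyl)-3-oxopropan-2-yl]dodec-2-enamide (open form; in equilibrium with the 3-amidochroman-2-ol lactol) | CCCCCCCCC/C=C/C(=O)N[C@@H](Cc1ccccc1O)C=O | intermediate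
6 | (E)-N-[(3S,5S)-2-hydroxy-6-oxo-1-oxaspiro[4.5]deca-7,9-dien-3-yl]dodec-2-enamide (anomers) | CCCCCCCCC/C=C/C(=O)N[C@H]1C[C@]2(OC1O)C=CC=CC2=O | intermediate
7 | (E)-N-[(2S)-1-[(1S)-1-hydroxy-2-oxocyclohexa-3,5-dien-1-yl]-3-oxopropan-2-yl]dodec-2-enamide | CCCCCCCCC/C=C/C(=O)N[C@H](C=O)C[C@]1(O)C=CC=CC1=O | intermediate
8 | (E)-N-[1,6-dihydroxy-4-methoxy-9-oxobicyclo[3.3.1]non-2-en-7-yl]dodec-2-enamide, configured as 9 at C1, C4, C5, C6, C7 (4-OMe exo-axial, 6-OH axial syn to C9=O, 7-amide equatorial) | CCCCCCCCC/C=C/C(=O)N[C@H]1C[C@@]2(O)C(=O)[C@@H]([C@H]1O)[C@H](OC)C=C2 | intermediate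
9 | (E)-N-[(1S,2S,3S,4S,5S,6R,7S)-2,3-epoxy-1,6-dihydroxy-4-methoxy-9-oxobicyclo[3.3.1]nonan-7-yl]dodec-2-enamide (epoxide O, 4-OMe and 1-OH all on the exo face of ring B; 6-OH cis to 7-NH) | CCCCCCCCC/C=C/C(=O)N[C@H]1C[C@@]2(O)C(=O)[C@@H]([C@H]1O)[C@H](OC)[C@@H]1O[C@@H]12 | target

**Step count and risks**

Total steps: 4. Longest linear sequence: 4 (1 → 2 → 4 → 5 → 9).

Steps most likely to fail:

1. Step 4. Four things can go wrong:
   - the ortho-dienone can dimerise by Diels–Alder reaction before the base stage;
   - the facial bias at C1 rests on 1,3-induction from C7 and may be modest; if C7 then epimerises in base, the wrong C1 epimer feeds the enantiomer;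
   - methoxide may add on the wrong face of C4;
   - the peracid may attack the strained C9 ketone (Baeyer–Villiger) or be consumed by iodobenzene.

   Fallback, setting out from 5 and returning at 9, reverses the ring order. Treat 5 with 4-iodotoluene (20 mol %), mCPBA (3 equiv) and H2O (5 equiv) in CH2Cl2/(CF3)2CHOH at 0 °C. The trivalent iodine species formed in situ carries out the same dearomative lactolisation, and the excess peracid epoxidises the distal diene bond cis to the spiro oxygen. This gives the stable, non-dimerising (E)-N-[(3S,5S,9S,10S)-9,10-epoxy-2-hydroxy-6-oxo-1-oxaspiro[4.5]dec-7-en-3-yl]dodec-2-enamide F1. F1 can be chromatographed free of its C1 epimer. K2CO3 in MeOH at 0 °C then opens the lactol and runs the oxa-Michael/aldol closure of ring A to give 9.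

2. Step 3. Over-reduction to the alcohol or loss of configuration at the α-carbon is possible. Fallback, setting out from 4 and returning at 5, is a two-stage redox detour. LiBH4 in THF (0 °C to rt) reduces the ester fully to (E)-N-[(2S)-1-hydroxy-3-(2-hydroxyphenyl)propan-2-yl]dodec-2-enamide F2. The primary alcohol is then oxidised with SO3·pyridine, DMSO and i-Pr2NEt in CH2Cl2 at 0 °C, which does not touch the phenol, to give 5.

3. Step 2. Competing acylation of the phenol or a sluggish coupling of the enoic acid is possible. Fallback, setting out from 3 and returning at 4, uses an isolated active ester. Acid 3 is condensed with N-hydroxysuccinimide and N,N'-diisopropylcarbodiimide in EtOAc to give succinimidyl (E)-dodec-2-enoate F3. F3 then acylates only the amine of 2 under NaHCO3 in THF/H2O to give 4.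

**Further compounds**

F1 | step 4 | (E)-N-[(3S,5S,9S,10S)-9,10-epoxy-2-hydroxy-6-oxo-1-oxaspiro[4.5]dec-7-en-3-yl]dodec-2-enamide | CCCCCCCCC/C=C/C(=O)N[C@H]1C[C@]2(OC1O)[C@H]3O[C@H]3C=CC2=O
F2 | step 3 | (E)-N-[(2S)-1-hydroxy-3-(2-hydroxyphenyl)propan-2-yl]dodec-2-enamide | CCCCCCCCC/C=C/C(=O)N[C@@H](Cc1ccccc1O)CO
F3 | step 2 | succinimidyl (E)-dodec-2-enoate | CCCCCCCCC/C=C/C(=O)ON1C(=O)CCC1=O
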